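## Analysis of the target

The target is a flavonol: a chromen-4-one in which the benzo ring A is fused to the pyranone ring C, with the aryl ring B on C2. It carries sulfate monoesters on the enolic O3 of ring C and on O3' of ring B. There are no stereocentres, so the whole problem is connectivity and the differentiation of five oxygens: O7 is methylated, O3 and O3' are sulfated, O5 and O4' stay free. O5–H is hydrogen-bonded to the C4 carbonyl. This makes it the least reactive hydroxyl and makes an O5 alkyl ether the one most easily cleaved by a chelating Lewis acid. O4'–H is conjugated through ring B and C2=C3 with the carbonyl and is the most acidic of the remaining hydroxyls. The sulfate monoesters are the sensitive groups: they solvolyse in acid, do not survive Lewis acids and make the compounds very polar, so they must be introduced at the end and followed only by a neutral step. The hard part is therefore the order of protecting-group events, in particular masking O4' while its neighbour O3' is sulfated. The strategy rests on C4a of ring A, which is ortho to O1, ortho to the C5 oxygen and para to the C7 oxygen. It is the most nucleophilic carbon of a phloroglucinol-type ring, so the C4–C4a bond can be made by acylation. In a 3,5-dimethoxyphenoxy precursor the two candidate carbons are identical.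

## Retrosynthetic reasoning

Target 14 to 13. The last bond cut is the O4'–benzyl bond. A benzyl ether is chosen because hydrogenolysis is neutral and leaves aryl and enol sulfates intact; any acid-removable group at O4' would endanger the sulfates.

13 to 12. The two S–O bonds at O3 and O3' are cut together. The forward sulfation must reach the enolic, hydrogen-bonded O3–H and the phenolic O3'–H. The chelated O5–H is expected to stay free without protection, so only O4' needs a mask.

12 to 11. The O4'–CH2 bond is cut, leading back to rhamnetin 11. The forward step has to alkylate one of four hydroxyls and relies on O4'–H being the most acidic. A ring B building block with O3' and O4' protected differently would avoid this selective step. It would, however, force the O5 methyl ether to be cleaved by a Lewis acid next to a benzyl ether on ring B, which is a worse selectivity problem. The uniform benzyl series allows one robust operation down to 11.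

11 to 10. Three O–benzyl bonds and the O5–CH3 bond are cut in one operation. The forward reaction must leave the O7 methyl ether alone; chelation to the C4 carbonyl is what distinguishes O5 from O7.

10 to 8 through 9. This is the strategic disconnection, C4–C4a. Cutting here, and not at O1–C2 or C2–C3, turns ring A into an intact, commercial, symmetric phenol with the 7-methoxy group already in place. All carbons of ring C then sit in one acrylic acid, 8. The forward reaction must activate the acid (mixed anhydride 9) and acylate ring A ortho to the ether oxygen.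

8 to 7. The acid is masked as its ethyl ester through the assembly; the forward step is a saponification that must not hydrolyse the aryl enol ether.

7 to 5 and 6. The vinylic C–O bond (C2–O1 of the flavone) is cut. Phenol 6 displaces a sulfonate from the β-carbon of the acrylate 5, which uses the phenol as an O-nucleophile first and as a C-nucleophile later.

5 to 4. The enol O–S bond is cut; the β-keto ester 4 is the stable, easily made form of the three-carbon unit with O3 already attached.

4 to 2 and 3. The bond between the ketone carbon and the α-carbon (C2–C3 of the flavone) is cut. A crossed Claisen condensation joins the ring B acyl donor 2 to the glycolate 3, which supplies C3, C4 and O3.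

2 to 1. The acyl donor 2 is the activated form of the commercial acid 1.

## Alternatives that were turned down

Alternative 1: Ring A is made last by cutting C4a–C5. A 2-aryl-3-alkoxypyran-4-one with a 3-oxobutanoate chain on C6, A1, would be treated with a magnesium alkoxide. The vinylogous enolate would react through the pyranone carbon that becomes C4a with the ester carbonyl, and the new ring would tautomerise to the 5,7-dihydroxy pattern of A2.
- For: ring B arrives with O4' as benzyl ether and O3' as methoxymethyl ether, and O3 is also a methoxymethyl ether. The two oxygens to be sulfated can be freed together by mild acid while O4' stays blocked. On this point it is stronger than the chosen route, which needs a selective benzylation.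
- Against: A2 has both O5–H and O7–H free, so a selective 7-O-methylation must follow. That is feasible but costs a step. A1 is a tricarbonyl chain on a preformed pyranone and needs many steps to build. It can also close in other ways: aldol attack on the pyranone carbonyl, O-acylation, or reaction through the γ-carbon of the dienolate.
- Comparison: the chosen strategy takes ring A from a commercial phenol with the methyl ether in place and puts its risk on one C–C bond to a carbon of undoubted nucleophilicity.

Alternative 2: The cuts are C8a–O1, C4a–C4 and O1–C2. Fluoride would release an aryne from the silyl triflate A3. The carboxylate of the arylpropiolic acid A4 would add to the aryne carbon remote from the benzyloxy group, the aryl anion would take over the acyl group, and the resulting phenoxide would add to the ynone to give A5.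
- For: three bonds and ring C form in one flask. Ring A arrives with O5 benzylated and O7 methylated, so no chelation-controlled demethylation is needed, and ring B is already differentiated. On both counts it is stronger than the chosen route.
- Against: A5 has hydrogen at C3, so O3 must be introduced later by metalation and oxidation of an advanced flavone. A3 is a tetrasubstituted arene needing its own synthesis. The regiochemistry rests only on the inductive bias of one alkoxy group. Arylpropiolic acids decarboxylate easily, and the alkyne competes for the aryne.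
- Comparison: the chosen strategy has no regiochemical question, carries O3 from the first C–C bond, and uses ordinary reactions up to the key step.

Alternative 3: Ring B itself is cut at C2'–C3' and C1'–C6'. The 2-ethynylchromone A6 would take up 3-(benzyloxy)furan A7 in a [4+2] cycloaddition, with the nucleophilic furan C2 bonding to the terminal alkyne carbon. The oxygen bridge would open under a trace of acid to give A8 with O3'–H free next to the O4' benzyl ether.
- For: this delivers the ring B pattern needed for sulfation without any selective protection. With O5 benzylated and O3 as methoxymethyl ether the endgame is the shortest of all. On the endgame it is clearly stronger than the chosen route.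
- Against: a ring B unit with the right oxygens is commercially available as a benzoic acid, so building it by cycloaddition spends steps on a solved problem. A6 requires the complete chromone with differentiated O5 and O7 plus an alkyne. That alkyne is only a vinylogous acceptor, further deactivated by the C3 alkoxy group. Furan cycloadditions are reversible and 3-alkoxyfurans are acid-sensitive. Both the orientation of the cycloaddition and the direction of bridge opening must be correct.
- Comparison: the chosen route is shorter and convergent from three commercial pieces, at the price of one late selective benzylation.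

Key step: step 6

Assumption: the target is drawn as the free bis(hydrogen sulfate). Compounds 13 and 14 would be handled as their dipotassium salts and are written in the neutral acid form. The free acid would be released only at the very end by cold cation exchange.

## Route

Step 1
Reactants: 1 3,4-bis(benzyloxy)benzoic acid
Product: 2 1-[3,4-bis(benzyloxy)benzoyl]-1H-imidazole
Conditions: CDI (1.1 equiv), THF, rt
Reagents that add atoms: 1,1'-carbonyldiimidazole, O=C(n1ccnc1)n1ccnc1
Why: Acyl activation as the acyl imidazole, driven by loss of carbon dioxide; the benzyl ethers are inert and the product is a non-enolisable acyl donor.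

Step 2
Reactants: 2 1-[3,4-bis(benzyloxy)benzoyl]-1H-imidazole; 3 ethyl 2-(benzyloxy)acetate
Product: 4 ethyl 2-(benzyloxy)-3-[3,4-bis(benzyloxy)phenyl]-3-oxopropanoate (racemic, enolisable)
Conditions: 3, LiN(SiMe3)2 (2.2 equiv), THF, −78 °C; then 2, −78 → −20 °C; cold 1 M HCl
Reagents that add atoms: none
Why: Crossed Claisen condensation of a glycolate ester enolate with an acyl imidazole; the second equivalent of base deprotonates the more acidic product, and the low temperature should suppress Wittig rearrangement of the benzyloxy enolate.

Step 3
Reactants: 4 ethyl 2-(benzyloxy)-3-[3,4-bis(benzyloxy)phenyl]-3-oxopropanoate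
Product: 5 ethyl (E)-2-(benzyloxy)-3-[3,4-bis(benzyloxy)phenyl]-3-{[(4-methylphenyl)sulfonyl]oxy}prop-2-enoate
Conditions: TsCl, TMEDA, LiCl, MeCN, 0 °C → rt
Reagents that add atoms: p-toluenesulfonyl chloride, Cc1ccc(S(=O)(=O)Cl)cc1
Why: O-sulfonylation of the β-keto ester enolate at the ketone oxygen; lithium chelation between the two carbonyl oxygens should place the tosyloxy group cis to the ester, which is the (E) isomer by the priority rules. A minor geometric isomer need not be removed because step 6 is stereoconvergent.

Step 4
Reactants: 5 ethyl (E)-2-(benzyloxy)-3-[3,4-bis(benzyloxy)phenyl]-3-{[(4-methylphenyl)sulfonyl]oxy}prop-2-enoate; 6 3,5-dimethoxyphenol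
Product: 7 ethyl (E)-2-(benzyloxy)-3-[3,4-bis(benzyloxy)phenyl]-3-(3,5-dimethoxyphenoxy)prop-2-enoate
Conditions: Cs2CO3 (1.5 equiv), DMF, 70 °C
Reagents that add atoms: none
Why: Nucleophilic vinylic substitution by addition–elimination: the phenoxide adds to the β-carbon of the acrylate, and the ester-stabilised carbanion expels tosylate. Retention is expected to give the aryloxy group cis to the ester, and any other isomer is carried forward.

Step 5
Reactants: 7 ethyl (E)-2-(benzyloxy)-3-[3,4-bis(benzyloxy)phenyl]-3-(3,5-dimethoxyphenoxy)prop-2-enoate
Product: 8 (E)-2-(benzyloxy)-3-[3,4-bis(benzyloxy)phenyl]-3-(3,5-dimethoxyphenoxy)prop-2-enoic acid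
Conditions: LiOH·H2O (4 equiv), THF/MeOH/H2O, 50 °C; then 1 M HCl to pH 3, 0 °C
Reagents that add atoms: lithium hydroxide, [Li+].[OH-]
Why: Saponification of the ethyl ester; once the carboxylate has formed the acrylate is no longer an acceptor, and the cold, mildly acidic work-up should spare the aryl enol ether.

Step 6
Reactants: 8 (E)-2-(benzyloxy)-3-[3,4-bis(benzyloxy)phenyl]-3-(3,5-dimethoxyphenoxy)prop-2-enoic acid
Product: 10 3-(benzyloxy)-2-[3,4-bis(benzyloxy)phenyl]-5,7-dimethoxy-4H-chromen-4-one, via mixed trifluoroacetic anhydride 9 (not isolated)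
Conditions: (CF3CO)2O (1.3 equiv), CH2Cl2, 0 °C → rt
Reagents that add atoms: none
Why: Intramolecular Friedel–Crafts acylation: trifluoroacetic anhydride converts the acid into the mixed anhydride 9, whose acyl carbon (as such or as the donor-stabilised acylium ion) is attacked by the ring A carbon ortho to the ether oxygen, and loss of a proton from the arenium ion gives the C4–C4a bond. The closest known reaction type is the acid- or anhydride-mediated cyclisation of β-aryloxyacrylic and β-aryloxycinnamic acids to chromones and flavones. Ring C closes as a six-membered ring by 6-exo-trig attack of the arene on the acyl carbon, and no stereocentre is formed. Three selectivities are needed. Site: the two carbons ortho to the ether oxygen are equivalent by the symmetry of the 3,5-dimethoxyphenoxy group, and the third activated carbon, between the methoxy groups, cannot reach the acyl group. Geometry: only the isomer with the acyl group cis to the aryloxy group can close, and the other isomer should feed into it because both the push–pull acylium ion and the C2-protonated enol ether rotate easily about the C2–C3 bond. Chemoselectivity: closure onto ring B would need a five-membered transition state to a strained inden-1-one on a less electron-rich arene, and intermolecular trifluoroacetylation of ring A is limited by the small excess of anhydride at 0 °C, after which the new carbonyl deactivates the ring. The benzyl ethers and the aryl enol ether should survive because neither a strong Lewis acid nor water is present.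

Step 7
Reactants: 10 3-(benzyloxy)-2-[3,4-bis(benzyloxy)phenyl]-5,7-dimethoxy-4H-chromen-4-one
Product: 11 2-(3,4-dihydroxyphenyl)-3,5-dihydroxy-7-methoxy-4H-chromen-4-one (rhamnetin)
Conditions: BCl3 (8 equiv), C6HMe5 (6 equiv), CH2Cl2, −78 → 0 °C; MeOH, then 1 M HCl/MeOH, 40 °C
Reagents that add atoms: none
Why: Lewis-acid ether cleavage: BCl3 removes the three benzyl groups, with pentamethylbenzene trapping the benzyl cations so that ring A is not C-benzylated. It also cleaves the O5 methyl ether, which is activated by six-membered chelation to the C4 carbonyl, while the unchelated O7 methyl ether is not attacked at this temperature.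

Step 8
Reactants: 11 2-(3,4-dihydroxyphenyl)-3,5-dihydroxy-7-methoxy-4H-chromen-4-one
Product: 12 2-[4-(benzyloxy)-3-hydroxyphenyl]-3,5-dihydroxy-7-methoxy-4H-chromen-4-one
Conditions: BnBr (1.05 equiv), KHCO3 (1.5 equiv), DMF, 40 °C
Reagents that add atoms: benzyl bromide, BrCc1ccccc1
Why: Williamson ether synthesis under acidity control: the weak base should ionise only O4'–H, whose anion is delocalised through ring B and C2=C3 into the carbonyl, while O3–H and O5–H are hydrogen-bonded to that carbonyl and O3'–H lacks this conjugation. The known preference of quercetin for benzylation at O7 and O4' before O3 is the analogy.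

Step 9
Reactants: 12 2-[4-(benzyloxy)-3-hydroxyphenyl]-3,5-dihydroxy-7-methoxy-4H-chromen-4-one
Product: 13 2-[4-(benzyloxy)-3-(sulfooxy)phenyl]-5-hydroxy-7-methoxy-4-oxo-4H-chromen-3-yl hydrogen sulfate
Conditions: SO3·pyridine (10 equiv), pyridine/DMF, 50 °C; aq. KOH to pH 8
Reagents that add atoms: sulfur trioxide–pyridine complex, [O-]S(=O)(=O)[n+]1ccccc1
Why: O-sulfonation of the phenolic O3'–H and the enolic O3–H with an amine–SO3 complex; the strongly chelated O5–H is expected not to react, and the basic work-up keeps the sulfates as stable salts.

Step 10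
Reactants: 13 2-[4-(benzyloxy)-3-(sulfooxy)phenyl]-5-hydroxy-7-methoxy-4-oxo-4H-chromen-3-yl hydrogen sulfate
Product: 14 5-hydroxy-2-[4-hydroxy-3-(sulfooxy)phenyl]-7-methoxy-4-oxo-4H-chromen-3-yl hydrogen sulfate
Conditions: H2 (1 atm), 10% Pd/C, MeOH/H2O, rt; cation-exchange resin (H+ form), 0 °C
Reagents that add atoms: none
Why: Catalytic hydrogenolysis of the benzyl aryl ether at neutral pH, which sulfate monoester salts and the flavone C2=C3 bond tolerate; brief cold cation exchange gives the acid form.

## Compound list

1 | 3,4-bis(benzyloxy)benzoic acid | OC(=O)c1ccc(OCc2ccccc2)c(OCc2ccccc2)c1 | starting material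
2 | 1-[3,4-bis(benzyloxy)benzoyl]-1H-imidazole | O=C(c1ccc(OCc2ccccc2)c(OCc2ccccc2)c1)n1ccnc1 | intermediate
3 | ethyl 2-(benzyloxy)acetate | CCOC(=O)COCc1ccccc1 | starting material
4 | ethyl 2-(benzyloxy)-3-[3,4-bis(benzyloxy)phenyl]-3-oxopropanoate (racemic) | CCOC(=O)C(OCc1ccccc1)C(=O)c1ccc(OCc2ccccc2)c(OCc2ccccc2)c1 | intermediate
5 | ethyl (E)-2-(benzyloxy)-3-[3,4-bis(benzyloxy)phenyl]-3-{[(4-methylphenyl)sulfonyl]oxy}prop-2-enoate | CCOC(=O)/C(OCc1ccccc1)=C(\OS(=O)(=O)c1ccc(C)cc1)c1ccc(OCc2ccccc2)c(OCc2ccccc2)c1 | intermediate
6 | 3,5-dimethoxyphenol | COc1cc(O)cc(OC)c1 | starting material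
7 | ethyl (E)-2-(benzyloxy)-3-[3,4-bis(benzyloxy)phenyl]-3-(3,5-dimethoxyphenoxy)prop-2-enoate | CCOC(=O)/C(OCc1ccccc1)=C(\Oc1cc(OC)cc(OC)c1)c1ccc(OCc2ccccc2)c(OCc2ccccc2)c1 | intermediate
8 | (E)-2-(benzyloxy)-3-[3,4-bis(benzyloxy)phenyl]-3-(3,5-dimethoxyphenoxy)prop-2-enoic acid | OC(=O)/C(OCc1ccccc1)=C(\Oc1cc(OC)cc(OC)c1)c1ccc(OCc2ccccc2)c(OCc2ccccc2)c1 | intermediate
9 | (E)-2-(benzyloxy)-3-[3,4-bis(benzyloxy)phenyl]-3-(3,5-dimethoxyphenoxy)prop-2-enoic trifluoroacetic anhydride | O=C(OC(=O)C(F)(F)F)/C(OCc1ccccc1)=C(\Oc1cc(OC)cc(OC)c1)c1ccc(OCc2ccccc2)c(OCc2ccccc2)c1 | intermediate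
10 | 3-(benzyloxy)-2-[3,4-bis(benzyloxy)phenyl]-5,7-dimethoxy-4H-chromen-4-one | COc1cc(OC)c2c(=O)c(OCc3ccccc3)c(-c3ccc(OCc4ccccc4)c(OCc4ccccc4)c3)oc2c1 | intermediate
11 | 2-(3,4-dihydroxyphenyl)-3,5-dihydroxy-7-methoxy-4H-chromen-4-one (rhamnetin) | COc1cc(O)c2c(=O)c(O)c(-c3ccc(O)c(O)c3)oc2c1 | intermediate
12 | 2-[4-(benzyloxy)-3-hydroxyphenyl]-3,5-dihydroxy-7-methoxy-4H-chromen-4-one | COc1cc(O)c2c(=O)c(O)c(-c3ccc(OCc4ccccc4)c(O)c3)oc2c1 | intermediate
13 | 2-[4-(benzyloxy)-3-(sulfooxy)phenyl]-5-hydroxy-7-methoxy-4-oxo-4H-chromen-3-yl hydrogen sulfate | COc1cc(O)c2c(=O)c(OS(=O)(=O)O)c(-c3ccc(OCc4ccccc4)c(OS(=O)(=O)O)c3)oc2c1 | intermediate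
14 | 5-hydroxy-2-[4-hydroxy-3-(sulfooxy)phenyl]-7-methoxy-4-oxo-4H-chromen-3-yl hydrogen sulfate | COc1cc(O)c2c(=O)c(OS(=O)(=O)O)c(-c3ccc(O)c(OS(=O)(=O)O)c3)oc2c1 | target

## Step count and least certain steps

Total step count: 10. Longest linear sequence: 10 steps (1 to 14); 3 and 6 enter at steps 2 and 4.

Step 6 (key step). The cyclisation could stall because the acyl group is a vinylogous carbonate and only weakly electrophilic. It could also be diverted by trifluoroacetylation of the electron-rich ring A, by acid-induced cleavage of the aryl enol ether, or by closure onto ring B from the wrong geometric isomer. The fallback abandons the acylation and closes ring C at O1–C2; it sets out from 1 and comes back at 11.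
- Acid 1 is converted with oxalyl chloride and catalytic DMF into 3,4-bis(benzyloxy)benzoyl chloride F1.
- F1 acylates commercial 1-(2-hydroxy-4,6-dimethoxyphenyl)ethanone in pyridine to give 2-acetyl-3,5-dimethoxyphenyl 3,4-bis(benzyloxy)benzoate F2.
- Baker–Venkataraman rearrangement (KOH, pyridine, 50 °C) gives 1-[3,4-bis(benzyloxy)phenyl]-3-(2-hydroxy-4,6-dimethoxyphenyl)propane-1,3-dione F3.
- Cyclodehydration (AcOH, catalytic H2SO4) gives 2-[3,4-bis(benzyloxy)phenyl]-5,7-dimethoxy-4H-chromen-4-one F4.
- Lithiation at C3 (LDA, THF, −78 °C), trimethyl borate and oxidation with H2O2/AcOH give 2-[3,4-bis(benzyloxy)phenyl]-3-hydroxy-5,7-dimethoxy-4H-chromen-4-one F5.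
- F5 is taken through the conditions of step 7 to 11.

Step 4. Addition to the β-carbon may be slow, because the acceptor is tetrasubstituted and carries donor groups on both alkene carbons. Sulfonyl transfer to the phenoxide or ester exchange could then compete. The fallback replaces addition–elimination by a metal-catalysed C–O coupling; it sets out from 4 and comes back at 7.
- The lithium enolate of 4 (LiN(SiMe3)2, THF, −78 °C) is trapped with N-phenylbis(trifluoromethanesulfonimide) to give ethyl (E)-2-(benzyloxy)-3-[3,4-bis(benzyloxy)phenyl]-3-{[(trifluoromethyl)sulfonyl]oxy}prop-2-enoate F6.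
- F6 is coupled with 6 using Pd2(dba)3, 2-(di-tert-butylphosphino)biphenyl and K3PO4 in toluene at 90 °C. This is the known palladium-catalysed coupling of vinyl triflates with phenols and gives 7.

Step 8. Site selectivity may be insufficient: alkylation at O3 and double alkylation are the likely failures, since the acidity gap between O4'–H and O3–H is moderate. The fallback replaces direct alkylation by stepwise unmasking of esters; it sets out from 11 and comes back at 12.
- 11 is peracetylated (Ac2O, pyridine) to 2-(3,4-diacetoxyphenyl)-7-methoxy-4-oxo-4H-chromene-3,5-diyl diacetate F7.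
- Benzyl bromide, K2CO3 and KI in refluxing acetone replace the most labile acetate, the one on O4' that is para-conjugated to the carbonyl, by benzyl. This gives 2-[3-acetoxy-4-(benzyloxy)phenyl]-7-methoxy-4-oxo-4H-chromene-3,5-diyl diacetate F8.
- Methanolysis (K2CO3, MeOH, rt) removes the remaining acetates and gives 12.

Step 9. Sulfation of the hindered, hydrogen-bonded O3–H may be incomplete and leave a monosulfate, or sulfate may be lost by hydrolysis during isolation. The fallback installs the sulfates as neutral, chromatographable diesters; it sets out from 12 and comes back at 13.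
- 12 is treated with 2,2,2-trichloroethyl chlorosulfate, Et3N and DMAP in THF to give 2-[4-(benzyloxy)-3-{[(2,2,2-trichloroethoxy)sulfonyl]oxy}phenyl]-5-hydroxy-7-methoxy-4-oxo-4H-chromen-3-yl 2,2,2-trichloroethyl sulfate F9.
- Reductive removal of the trichloroethyl groups from F9 with zinc dust and ammonium formate in MeOH gives 13.

## Further compounds

F1 | step 6 | 3,4-bis(benzyloxy)benzoyl chloride | O=C(Cl)c1ccc(OCc2ccccc2)c(OCc2ccccc2)c1
F2 | step 6 | 2-acetyl-3,5-dimethoxyphenyl 3,4-bis(benzyloxy)benzoate | CC(=O)c1c(OC)cc(OC)cc1OC(=O)c1ccc(OCc2ccccc2)c(OCc2ccccc2)c1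
F3 | step 6 | 1-[3,4-bis(benzyloxy)phenyl]-3-(2-hydroxy-4,6-dimethoxyphenyl)propane-1,3-dione | COc1cc(O)c(C(=O)CC(=O)c2ccc(OCc3ccccc3)c(OCc3ccccc3)c2)c(OC)c1
F4 | step 6 | 2-[3,4-bis(benzyloxy)phenyl]-5,7-dimethoxy-4H-chromen-4-one | COc1cc(OC)c2c(=O)cc(-c3ccc(OCc4ccccc4)c(OCc4ccccc4)c3)oc2c1
F5 | step 6 | 2-[3,4-bis(benzyloxy)phenyl]-3-hydroxy-5,7-dimethoxy-4H-chromen-4-one | COc1cc(OC)c2c(=O)c(O)c(-c3ccc(OCc4ccccc4)c(OCc4ccccc4)c3)oc2c1
F6 | step 4 | ethyl (E)-2-(benzyloxy)-3-[3,4-bis(benzyloxy)phenyl]-3-{[(trifluoromethyl)sulfonyl]oxy}prop-2-enoate | CCOC(=O)/C(OCc1ccccc1)=C(\OS(=O)(=O)C(F)(F)F)c1ccc(OCc2ccccc2)c(OCc2ccccc2)c1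
F7 | step 8 | 2-(3,4-diacetoxyphenyl)-7-methoxy-4-oxo-4H-chromene-3,5-diyl diacetate | COc1cc(OC(C)=O)c2c(=O)c(OC(C)=O)c(-c3ccc(OC(C)=O)c(OC(C)=O)c3)oc2c1
F8 | step 8 | 2-[3-acetoxy-4-(benzyloxy)phenyl]-7-methoxy-4-oxo-4H-chromene-3,5-diyl diacetate | COc1cc(OC(C)=O)c2c(=O)c(OC(C)=O)c(-c3ccc(OCc4ccccc4)c(OC(C)=O)c3)oc2c1
F9 | step 9 | 2-[4-(benzyloxy)-3-{[(2,2,2-trichloroethoxy)sulfonyl]oxy}phenyl]-5-hydroxy-7-methoxy-4-oxo-4H-chromen-3-yl 2,2,2-trichloroethyl sulfate | COc1cc(O)c2c(=O)c(OS(=O)(=O)OCC(Cl)(Cl)Cl)c(-c3ccc(OCc4ccccc4)c(OS(=O)(=O)OCC(Cl)(Cl)Cl)c3)oc2c1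
A1 | alternative 1 | methyl 4-{6-[4-(benzyloxy)-3-(methoxymethoxy)phenyl]-5-(methoxymethoxy)-4-oxo-4H-pyran-2-yl}-3-oxobutanoate | COC(=O)CC(=O)Cc1cc(=O)c(OCOC)c(-c2ccc(OCc3ccccc3)c(OCOC)c2)o1
A2 | alternative 1 | 2-[4-(benzyloxy)-3-(methoxymethoxy)phenyl]-5,7-dihydroxy-3-(methoxymethoxy)chromen-4-one | COCOc1c(-c2ccc(OCc3ccccc3)c(OCOC)c2)oc2cc(O)cc(O)c2c1=O
A3 | alternative 2 | 3-(benzyloxy)-5-methoxy-2-(trimethylsilyl)phenyl trifluoromethanesulfonate | COc1cc(OCc2ccccc2)c([Si](C)(C)C)c(OS(=O)(=O)C(F)(F)F)c1
A4 | alternative 2 | 3-[4-(benzyloxy)-3-(methoxymethoxy)phenyl]prop-2-ynoic acid | COCOc1cc(C#CC(=O)O)ccc1OCc1ccccc1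
A5 | alternative 2 | 5-(benzyloxy)-2-[4-(benzyloxy)-3-(methoxymethoxy)phenyl]-7-methoxychromen-4-one | COCOc1cc(-c2cc(=O)c3c(OCc4ccccc4)cc(OC)cc3o2)ccc1OCc1ccccc1
A6 | alternative 3 | 5-(benzyloxy)-2-ethynyl-7-methoxy-3-(methoxymethoxy)chromen-4-one | COCOc1c(C#C)oc2cc(OC)cc(OCc3ccccc3)c2c1=O
A7 | alternative 3 | 3-(benzyloxy)furan | C(Oc1ccoc1)c1ccccc1
A8 | alternative 3 | 5-(benzyloxy)-2-[4-(benzyloxy)-3-hydroxyphenyl]-7-methoxy-3-(methoxymethoxy)chromen-4-one | COCOc1c(-c2ccc(OCc3ccccc3)c(O)c2)oc2cc(OC)cc(OCc3ccccc3)c2c1=O
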